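All runs are calculated from invented constants; noise was put on by code.

In a one-step world, substrate and coupling partner give first product and nothing else, so substrate lost equals first product found, and the bench rule caps the yield at the partner charge over the substrate charge. That cap is 30.0% for Sunday's run, where the partner is the limiting reagent.

the same everywhere: substrate 0.25 M
- Sunday's: coupling partner 0.075 M; run made earlier
- Thursday's: coupling partner 0.88 M; run made earlier
- zeta: coupling partner 0.125 M; time 1.0 h
- eta: coupling partner 0.200 M; time 1.0 h
- delta: coupling partner 1.00 M; time 1.0 h

| run | time / min | first product / % | substrate / % |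
|---|---|---|---|
| Sunday's | 5.00 | 5.2 | 93.9 |
| Sunday's | 12.0 | 10.4 | 88.7 |
| Sunday's | 25.0 | 16.5 | 81.9 |
| Sunday's | 60.0 | 21.9 | 74.7 |
| Thursday's | 8.00 | 41.7 | 33.0 |
| Thursday's | 20.0 | 52.1 | 8.7 |
| Thursday's | 40.0 | 45.4 | 1.3 |
| Thursday's | 60.0 | 35.6 | 0 |

(scatter of a reading: 0.3 percentage points)

* final first product, as a percentage of the substrate charged, for each flask in turn (zeta, eta, delta)

- what was read earlier has a scatter of 0.3 percentage points, one standard deviation
- a reading or a percentage of first product counts all its forms, free or not

Sunday's run at 60.0 min breaks the rule: 25.3% of the substrate is lost, but 21.9% is found, so 3.40% is missing, far above the scatter. I assume each missing part took a second partner. This gives the partner cost, 1.13, the partner spent per substrate lost.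

I call that cost g, hold it fixed and integrate the rate in closed form: the logarithm of the fraction of substrate left over the fraction of partner left grows linearly in time, with slope (g[substrate] − [partner]) k, both concentrations as charged. Sunday's 25.0 min reading gives k = 0.183 M⁻¹ min⁻¹.

The border shows on Thursday, with 11.7 times Sunday's partner: at 8.00 min the cost already reads 1.38, so a fixed cost doesn't carry to delta, and I give delta no number.

For zeta I reckon 39.4% lost and 34.1% first product; for eta, 51.0%.

The forecast says 36%, 52% and 30%, slightly above mine, and it sees “a bound first product that reacts before it is released”.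

The flasks give 34.6%, 48.6% and 26.5%.

    substrate + coupling partner → first product (k = 0.00310 M⁻¹ s⁻¹)
    coupling partner + first product → double product (k = 0.00290 M⁻¹ s⁻¹)
    coupling partner + double product → tris adduct (k = 8.90 × 10⁻⁵ M⁻¹ s⁻¹)
    coupling partner + first product → over-reaction product (k = 0.00760 M⁻¹ s⁻¹)
    crystals ⇌ first product, rate k5*(cs5 - [first product]) while solid is left; crystals form when [first product] > cs5 (solubility = 6.00 mM, k = 0.0190 s⁻¹)

In delta at 1.0 h, 24.7% of the 26.5% first product stands as crystals; at 10.0 h first product reads 0%, and a reading that late would put the forecast's 30% out. Partner spent per substrate lost by 1.0 h is 1.13 in zeta, 1.17 in eta and 1.76 in delta, against the reading of 1.13 from Sunday's run.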